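**Retrosynthetic overview**
- Target ⇐ global O‑debenzylation and desilylation of a protected β‑silyloxy aryl ketone, itself made from a 1,3‑diol by primary silylation and oxidation of a sacrificial benzylic carbinol.
- 1,3‑Diol ⇐ reductive auxiliary removal from a syn‑aldol adduct. Key C–C bond: boron enolate of an arylacetyl oxazolidinone (ring B carrying the finished lactone) plus O‑benzylvanillin, which sets the side‑chain stereocentre.
- Arylacetic acid ⇐ oxidative cleavage of an aryl allyl group installed by Claisen rearrangement of O‑allylvanillin.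
- trans‑Lactone ⇐ anti‑selective α‑benzylation of an (R)‑β‑benzyl‑γ‑butyrolactone, made by auxiliary‑controlled benzylation of a succinate imide, reduction and lactonisation.
- Ring order: the three arenes are bought; the γ‑butyrolactone is the only ring formed (step 9), before the side chain is built.

Assumption: the enolisable α‑aryl ketone stereocentre is configurationally stable under the near‑neutral conditions of steps 19–21; this is not verified experimentally.
Shorthand in names: ArV = 4‑(benzyloxy)‑3‑methoxyphenyl; ArL = 2‑(benzyloxy)‑3‑methoxy‑5‑{[(3R,4R)‑4‑[4‑(benzyloxy)‑3‑methoxybenzyl]‑5‑oxotetrahydrofuran‑3‑yl]methyl}phenyl (ring B of 23, attached through the carbon ortho to its OBn).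

**Route**

Step 1
Reactants: 1 vanillin; 2 allyl bromide
Product: 3 4-(allyloxy)-3-methoxybenzaldehyde
Conditions: K2CO3, acetone, reflux
Reagents that add atoms: none
Why: Williamson ether synthesis (SN2 of the phenoxide on the allylic bromide); the aldehyde is inert to carbonate.

Step 2
Reactants: 3 4-(allyloxy)-3-methoxybenzaldehyde
Product: 5 5-allylvanillin (3-allyl-4-hydroxy-5-methoxybenzaldehyde), via Claisen ortho-dienone 4 (not isolated)
Conditions: PhNEt2, 200 °C
Reagents that add atoms: none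
Why: Aromatic Claisen [3,3]-rearrangement delivers the allyl group to the only free ortho position and the dienone tautomerises to the phenol.

Step 3
Reactants: 5 5-allylvanillin; 6 benzyl bromide
Product: 7 3-allyl-4-(benzyloxy)-5-methoxybenzaldehyde
Conditions: K2CO3, DMF, 60 °C
Reagents that add atoms: none
Why: Williamson benzylation gives a phenol protecting group that survives all later basic, reducing and oxidising steps until the final hydrogenolysis.

Step 4
Reactants: 7 3-allyl-4-(benzyloxy)-5-methoxybenzaldehyde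
Product: 8 [3-allyl-4-(benzyloxy)-5-methoxyphenyl]methanol
Conditions: NaBH4, MeOH, 0 °C
Reagents that add atoms: none
Why: Chemoselective borohydride reduction of the aldehyde; the isolated alkene and ethers are untouched.

Step 5
Reactants: 8 [3-allyl-4-(benzyloxy)-5-methoxyphenyl]methanol
Product: 9 1-allyl-2-(benzyloxy)-5-(bromomethyl)-3-methoxybenzene
Conditions: PBr3, CH2Cl2, 0 °C
Reagents that add atoms: phosphorus tribromide, BrP(Br)Br
Why: Bromination of an electron-rich benzylic alcohol through its phosphite ester (SN2) is fast at 0 °C and leaves the terminal alkene alone.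

Step 6
Reactants: 10 mono-tert-butyl succinate; 11 (R)-4-benzyl-2-oxazolidinone
Product: 13 tert-butyl 4-[(4R)-4-benzyl-2-oxooxazolidin-3-yl]-4-oxobutanoate, via mixed pivalic anhydride 12 (not isolated)
Conditions: PivCl, Et3N, THF, −20 °C; then LiCl, 11, −20 °C → rt
Reagents that add atoms: none
Why: Mixed-anhydride N-acylation of the oxazolidinone occurs at the unhindered succinyl carbonyl and leaves the tert-butyl ester intact.

Step 7
Reactants: 13 succinate imide; 9 benzylic bromide
Product: 15 tert-butyl (3R)-3-[3-allyl-4-(benzyloxy)-5-methoxybenzyl]-4-[(4R)-4-benzyl-2-oxooxazolidin-3-yl]-4-oxobutanoate, via sodium Z-enolate 14 (not isolated)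
Conditions: NaHMDS, THF, −78 °C; then 9, −78 → −30 °C
Reagents that add atoms: none
Why: Evans asymmetric alkylation: the chelated Z-enolate (formed only α to the more acidic imide) is benzylated on the face opposite the auxiliary benzyl group, setting the (R) centre that becomes the lactone β-carbon.

Step 8
Reactants: 15 alkylated imide
Product: 16 tert-butyl (3R)-4-[3-allyl-4-(benzyloxy)-5-methoxyphenyl]-3-(hydroxymethyl)butanoate
Conditions: LiBH4, MeOH (1 equiv), THF, 0 °C
Reagents that add atoms: none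
Why: Reductive auxiliary cleavage: LiBH4 reduces the activated imide carbonyl to the primary alcohol much faster than the tert-butyl ester, and the stereocentre is not enolised.

Step 9
Reactants: 16 hydroxy tert-butyl ester
Product: 18 (4R)-4-[3-allyl-4-(benzyloxy)-5-methoxybenzyl]dihydrofuran-2(3H)-one, via hydroxy acid 17 (not isolated)
Conditions: TFA/CH2Cl2 (1:4), 0 °C → rt
Reagents that add atoms: none
Why: Acid cleaves the tert-butyl ester and the γ-hydroxy acid closes to the five-membered lactone (acid-catalysed lactonisation) without touching the stereocentre.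

Step 10
Reactants: 19 O-benzylvanillin (4-(benzyloxy)-3-methoxybenzaldehyde)
Product: 20 [4-(benzyloxy)-3-methoxyphenyl]methanol
Conditions: NaBH4, MeOH, 0 °C
Reagents that add atoms: none
Why: Simple borohydride reduction of an aromatic aldehyde.

Step 11
Reactants: 20 [4-(benzyloxy)-3-methoxyphenyl]methanol
Product: 21 1-(benzyloxy)-4-(bromomethyl)-2-methoxybenzene
Conditions: PBr3, CH2Cl2, 0 °C (used fresh)
Reagents that add atoms: phosphorus tribromide, BrP(Br)Br
Why: Standard benzylic alcohol-to-bromide conversion (SN2 on the phosphite ester).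

Step 12
Reactants: 18 (R)-β-benzyl lactone; 21 benzylic bromide
Product: 23 (3R,4R)-4-[3-allyl-4-(benzyloxy)-5-methoxybenzyl]-3-[4-(benzyloxy)-3-methoxybenzyl]dihydrofuran-2(3H)-one, via lithium enolate 22 (not isolated)
Conditions: LiHMDS, THF, −78 °C; then 21, DMPU, −78 → −30 °C
Reagents that add atoms: none
Why: Lactone enolate alkylation occurs anti to the adjacent β-benzyl group (1,2-induction), giving the 3,4-trans (3R) centre as in matairesinol-type syntheses.

Step 13
Reactants: 23 trans-lactone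
Product: 25 2-ArL-acetaldehyde, via vicinal diol 24 (not isolated)
Conditions: OsO4 (2 mol%), NaIO4, 2,6-lutidine, dioxane/H2O (3:1), rt
Reagents that add atoms: osmium tetroxide, O=[Os](=O)(=O)=O (catalytic oxygen carrier); sodium periodate, [Na+].[O-]I(=O)(=O)=O (terminal oxidant)
Why: Lemieux–Johnson oxidation (dihydroxylation then glycol cleavage) shortens the allyl group by one carbon while lactone, benzyl ethers and arenes are inert.

Step 14
Reactants: 25 2-ArL-acetaldehyde
Product: 26 2-ArL-acetic acid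
Conditions: NaClO2, NaH2PO4, 2-methyl-2-butene, t-BuOH/H2O, 0 °C → rt (crude 25 used at once)
Reagents that add atoms: sodium chlorite, [Na+].[O-]Cl=O
Why: Pinnick oxidation converts the enolisable aldehyde to the acid under buffered conditions, with the alkene scavenger protecting the electron-rich arenes from HOCl.

Step 15
Reactants: 26 2-ArL-acetic acid; 11 (R)-4-benzyl-2-oxazolidinone
Product: 28 (4R)-4-benzyl-3-(2-ArL-acetyl)oxazolidin-2-one, via mixed pivalic anhydride 27 (not isolated)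
Conditions: PivCl, Et3N, THF, −20 °C; then LiCl, 11, −20 °C → rt
Reagents that add atoms: none
Why: Mixed-anhydride N-acylation under weakly basic, non-nucleophilic conditions attaches the auxiliary without opening or epimerising the lactone.

Step 16 (key step)
Reactants: 28 arylacetyl imide; 19 O-benzylvanillin
Product: 31 (4R)-4-benzyl-3-[(2R,3R)-2-ArL-3-ArV-3-hydroxypropanoyl]oxazolidin-2-one, via dibutylboron Z-enolate 29 (not isolated), via dibutylboron aldolate 30 (not isolated)
Conditions: Bu2BOTf (1.15 equiv), iPr2NEt, CH2Cl2, −78 → 0 °C; 19, −78 → 0 °C; pH 7 buffer, MeOH, 30% H2O2, 0 °C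
Reagents that add atoms: none
Why: Evans syn aldol: soft enolisation acts only on the acidic arylacetyl imide, and the Z-enolate adds through a Zimmerman–Traxler chair on the face set by the (R)-auxiliary, giving the (2R,3R) adduct whose C-2 is the future (S) centre of the target.

Step 17
Reactants: 31 syn-aldol adduct
Product: 32 (1R,2S)-2-ArL-1-ArV-propane-1,3-diol
Conditions: NaBH4, THF/H2O (4:1), 0 °C → rt
Reagents that add atoms: none
Why: Reductive auxiliary cleavage: borohydride in wet THF reduces the activated N-acyl oxazolidinone far faster than a γ-lactone and does not touch the stereocentres.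

Step 18
Reactants: 32 1,3-diol
Product: 33 (1R,2S)-2-ArL-1-ArV-3-[(tert-butyldimethylsilyl)oxy]propan-1-ol
Conditions: TBSCl (1.05 equiv), imidazole, CH2Cl2, 0 °C
Reagents that add atoms: tert-butyldimethylsilyl chloride, CC(C)(C)[Si](C)(C)Cl
Why: Selective silylation of the unhindered primary hydroxyl over the hindered secondary benzylic one.

Step 19
Reactants: 33 mono-TBS ether
Product: 34 (2S)-2-ArL-1-ArV-3-[(tert-butyldimethylsilyl)oxy]propan-1-one
Conditions: Dess–Martin periodinane, NaHCO3, CH2Cl2, 0 °C → rt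
Reagents that add atoms: none
Why: Buffered Dess–Martin oxidation turns the sacrificial benzylic carbinol into the aryl ketone under near-neutral conditions that do not enolise the adjacent α-aryl stereocentre.

Step 20
Reactants: 34 silyloxy ketone
Product: 35 (2S)-2-ArL-1-ArV-3-hydroxypropan-1-one
Conditions: HF·pyridine, pyridine, THF, 0 °C
Reagents that add atoms: none
Why: Fluoride desilylation under buffered, weakly acidic conditions avoids the E1cB elimination and enolisation that basic fluoride would cause.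

Step 21
Reactants: 35 tribenzyl ether of the target
Product: 36 CNP0191394.1, (3R,4R)-4-{4-hydroxy-3-[(2S)-3-hydroxy-1-(4-hydroxy-3-methoxyphenyl)-1-oxopropan-2-yl]-5-methoxybenzyl}-3-(4-hydroxy-3-methoxybenzyl)dihydrofuran-2(3H)-one
Conditions: H2 (1 atm), 10% Pd/C, EtOAc, rt (stopped after 3 equiv H2)
Reagents that add atoms: none
Why: Neutral catalytic hydrogenolysis cleaves the three aryl benzyl ethers faster than it attacks the electron-rich aryl ketone, and leaves the lactone and all three stereocentres untouched.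

**Compound list**
1 | vanillin | COc1cc(C=O)ccc1O | starting material
2 | allyl bromide | C=CCBr | starting material
3 | 4-(allyloxy)-3-methoxybenzaldehyde | COc1cc(C=O)ccc1OCC=C | intermediate
4 | 6-allyl-4-formyl-2-methoxycyclohexa-2,4-dien-1-one (racemic Claisen dienone) | COC1=CC(C=O)=CC(CC=C)C1=O | intermediate (not isolated)
5 | 5-allylvanillin (3-allyl-4-hydroxy-5-methoxybenzaldehyde) | COc1cc(C=O)cc(CC=C)c1O | intermediate
6 | benzyl bromide | BrCc1ccccc1 | starting material
7 | 3-allyl-4-(benzyloxy)-5-methoxybenzaldehyde | COc1cc(C=O)cc(CC=C)c1OCc1ccccc1 | intermediate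
8 | [3-allyl-4-(benzyloxy)-5-methoxyphenyl]methanol | COc1cc(CO)cc(CC=C)c1OCc1ccccc1 | intermediate
9 | 1-allyl-2-(benzyloxy)-5-(bromomethyl)-3-methoxybenzene | COc1cc(CBr)cc(CC=C)c1OCc1ccccc1 | intermediate
10 | mono-tert-butyl succinate (4-tert-butoxy-4-oxobutanoic acid) | CC(C)(C)OC(=O)CCC(=O)O | starting material
11 | (R)-4-benzyl-2-oxazolidinone | O=C1N[C@H](Cc2ccccc2)CO1 | starting material
12 | mixed pivalic anhydride of 10 | CC(C)(C)OC(=O)CCC(=O)OC(=O)C(C)(C)C | intermediate (not isolated)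
13 | tert-butyl 4-[(4R)-4-benzyl-2-oxooxazolidin-3-yl]-4-oxobutanoate | CC(C)(C)OC(=O)CCC(=O)N1[C@H](Cc2ccccc2)COC1=O | intermediate
14 | sodium Z-enolate of 13 | CC(C)(C)OC(=O)C/C=C(\[O-])N1[C@H](Cc2ccccc2)COC1=O.[Na+] | intermediate (not isolated)
15 | tert-butyl (3R)-3-[3-allyl-4-(benzyloxy)-5-methoxybenzyl]-4-[(4R)-4-benzyl-2-oxooxazolidin-3-yl]-4-oxobutanoate | CC(C)(C)OC(=O)C[C@@H](Cc1cc(OC)c(OCc2ccccc2)c(CC=C)c1)C(=O)N1[C@H](Cc2ccccc2)COC1=O | intermediate
16 | tert-butyl (3R)-4-[3-allyl-4-(benzyloxy)-5-methoxyphenyl]-3-(hydroxymethyl)butanoate | CC(C)(C)OC(=O)C[C@@H](Cc1cc(OC)c(OCc2ccccc2)c(CC=C)c1)CO | intermediate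
17 | (3R)-4-[3-allyl-4-(benzyloxy)-5-methoxyphenyl]-3-(hydroxymethyl)butanoic acid | OC(=O)C[C@@H](Cc1cc(OC)c(OCc2ccccc2)c(CC=C)c1)CO | intermediate (not isolated)
18 | (4R)-4-[3-allyl-4-(benzyloxy)-5-methoxybenzyl]dihydrofuran-2(3H)-one | O=C1C[C@@H](Cc2cc(OC)c(OCc3ccccc3)c(CC=C)c2)CO1 | intermediate
19 | O-benzylvanillin (4-(benzyloxy)-3-methoxybenzaldehyde) | COc1cc(C=O)ccc1OCc1ccccc1 | starting material
20 | [4-(benzyloxy)-3-methoxyphenyl]methanol | COc1cc(CO)ccc1OCc1ccccc1 | intermediate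
21 | 1-(benzyloxy)-4-(bromomethyl)-2-methoxybenzene | COc1cc(CBr)ccc1OCc1ccccc1 | intermediate
22 | lithium enolate of 18 | [Li+].[O-]C1=C[C@@H](Cc2cc(OC)c(OCc3ccccc3)c(CC=C)c2)CO1 | intermediate (not isolated)
23 | (3R,4R)-4-[3-allyl-4-(benzyloxy)-5-methoxybenzyl]-3-[4-(benzyloxy)-3-methoxybenzyl]dihydrofuran-2(3H)-one | COc1cc(C[C@H]2C(=O)OC[C@@H]2Cc2cc(OC)c(OCc3ccccc3)c(CC=C)c2)ccc1OCc1ccccc1 | intermediate
24 | 3-ArL-propane-1,2-diol (23 with allyl dihydroxylated; epimers at the carbinol) | COc1cc(C[C@H]2C(=O)OC[C@@H]2Cc2cc(OC)c(OCc3ccccc3)c(CC(O)CO)c2)ccc1OCc1ccccc1 | intermediate (not isolated)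
25 | 2-ArL-acetaldehyde | COc1cc(C[C@H]2C(=O)OC[C@@H]2Cc2cc(OC)c(OCc3ccccc3)c(CC=O)c2)ccc1OCc1ccccc1 | intermediate
26 | 2-ArL-acetic acid | COc1cc(C[C@H]2C(=O)OC[C@@H]2Cc2cc(OC)c(OCc3ccccc3)c(CC(=O)O)c2)ccc1OCc1ccccc1 | intermediate
27 | mixed pivalic anhydride of 26 | COc1cc(C[C@H]2C(=O)OC[C@@H]2Cc2cc(OC)c(OCc3ccccc3)c(CC(=O)OC(=O)C(C)(C)C)c2)ccc1OCc1ccccc1 | intermediate (not isolated)
28 | (4R)-4-benzyl-3-(2-ArL-acetyl)oxazolidin-2-one | COc1cc(C[C@H]2C(=O)OC[C@@H]2Cc2cc(OC)c(OCc3ccccc3)c(CC(=O)N3[C@H](Cc4ccccc4)COC3=O)c2)ccc1OCc1ccccc1 | intermediate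
29 | dibutylboron Z-enolate of 28 | COc1cc(C[C@H]2C(=O)OC[C@@H]2Cc2cc(OC)c(OCc3ccccc3)c(/C=C(\OB(CCCC)CCCC)N3[C@H](Cc4ccccc4)COC3=O)c2)ccc1OCc1ccccc1 | intermediate (not isolated)
30 | O-dibutylboryl aldolate of 31 | COc1cc(C[C@H]2C(=O)OC[C@@H]2Cc2cc(OC)c(OCc3ccccc3)c([C@@H](C(=O)N3[C@H](Cc4ccccc4)COC3=O)[C@@H](OB(CCCC)CCCC)c3ccc(OCc4ccccc4)c(OC)c3)c2)ccc1OCc1ccccc1 | intermediate (not isolated)
31 | (4R)-4-benzyl-3-[(2R,3R)-2-ArL-3-ArV-3-hydroxypropanoyl]oxazolidin-2-one | COc1cc(C[C@H]2C(=O)OC[C@@H]2Cc2cc(OC)c(OCc3ccccc3)c([C@@H](C(=O)N3[C@H](Cc4ccccc4)COC3=O)[C@@H](O)c3ccc(OCc4ccccc4)c(OC)c3)c2)ccc1OCc1ccccc1 | intermediate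
32 | (1R,2S)-2-ArL-1-ArV-propane-1,3-diol | COc1cc(C[C@H]2C(=O)OC[C@@H]2Cc2cc(OC)c(OCc3ccccc3)c([C@@H](CO)[C@@H](O)c3ccc(OCc4ccccc4)c(OC)c3)c2)ccc1OCc1ccccc1 | intermediate
33 | (1R,2S)-2-ArL-1-ArV-3-[(tert-butyldimethylsilyl)oxy]propan-1-ol | COc1cc(C[C@H]2C(=O)OC[C@@H]2Cc2cc(OC)c(OCc3ccccc3)c([C@@H](CO[Si](C)(C)C(C)(C)C)[C@@H](O)c3ccc(OCc4ccccc4)c(OC)c3)c2)ccc1OCc1ccccc1 | intermediate
34 | (2S)-2-ArL-1-ArV-3-[(tert-butyldimethylsilyl)oxy]propan-1-one | COc1cc(C[C@H]2C(=O)OC[C@@H]2Cc2cc(OC)c(OCc3ccccc3)c([C@@H](CO[Si](C)(C)C(C)(C)C)C(=O)c3ccc(OCc4ccccc4)c(OC)c3)c2)ccc1OCc1ccccc1 | intermediate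
35 | (2S)-2-ArL-1-ArV-3-hydroxypropan-1-one | COc1cc(C[C@H]2C(=O)OC[C@@H]2Cc2cc(OC)c(OCc3ccccc3)c([C@@H](CO)C(=O)c3ccc(OCc4ccccc4)c(OC)c3)c2)ccc1OCc1ccccc1 | intermediate
36 | CNP0191394.1 | COc1cc(C[C@H]2C(=O)OC[C@@H]2Cc2cc(OC)c(O)c([C@@H](CO)C(=O)c3ccc(O)c(OC)c3)c2)ccc1O | target

**Totals**
Total step count: 21. Longest linear sequence: 18 steps (1–5, 7–9, 12–21, from vanillin).

**Three steps most likely to fail**

Step 16 (aldol on the advanced imide; possible sluggish addition to the electron-rich aldehyde or competing lactone enolisation). The fallback sets out from acid 26 and comes back at diol 32. Acid 26 is coupled with (R)-4-benzylthiazolidine-2-thione (EDC·HCl, DMAP, CH2Cl2) to give the N-arylacetyl thiazolidinethione F1. Its chlorotitanium enolate (TiCl4, iPr2NEt, NMP, CH2Cl2, −78 → 0 °C, the "Evans-syn" titanium protocol) is added to 19 to give the (2R,3R) syn-aldol thioimide F2. NaBH4 in THF/EtOH at 0 °C then cleaves the very reactive thioimide to 32, which also bypasses step 17.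

Step 17 (imide reduction beside a lactone; possible lactone reduction or retro-aldol). The fallback sets out from 31 and comes back at 32. LiOH/H2O2 (THF/H2O, 0 °C) hydrolyses the imide to the (2R,3R)-2-ArL-3-ArV-3-hydroxypropanoic acid F3, and the acidic work-up recloses any opened lactone. BH3·SMe2 (THF, 0 °C → rt) then reduces only the carboxylic acid to give 32.

Step 20 (desilylation of a β-silyloxy ketone with an acidic α-H; possible elimination or epimerisation). The fallback sets out from diol 32 and comes back at 35. DDQ (1.2 equiv, CH2Cl2/dioxane, rt) dehydrogenates the electron-rich p-alkoxybenzylic secondary alcohol selectively in the presence of the primary alcohol, so the silyl ether stage (33, 34) is skipped altogether.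

**Further compounds**
F1 | step 16 | (4R)-4-benzyl-3-(2-ArL-acetyl)thiazolidine-2-thione | COc1cc(C[C@H]2C(=O)OC[C@@H]2Cc2cc(OC)c(OCc3ccccc3)c(CC(=O)N3[C@H](Cc4ccccc4)CSC3=S)c2)ccc1OCc1ccccc1
F2 | step 16 | (4R)-4-benzyl-3-[(2R,3R)-2-ArL-3-ArV-3-hydroxypropanoyl]thiazolidine-2-thione | COc1cc(C[C@H]2C(=O)OC[C@@H]2Cc2cc(OC)c(OCc3ccccc3)c([C@@H](C(=O)N3[C@H](Cc4ccccc4)CSC3=S)[C@@H](O)c3ccc(OCc4ccccc4)c(OC)c3)c2)ccc1OCc1ccccc1
F3 | step 17 | (2R,3R)-2-ArL-3-ArV-3-hydroxypropanoic acid | COc1cc(C[C@H]2C(=O)OC[C@@H]2Cc2cc(OC)c(OCc3ccccc3)c([C@@H](C(=O)O)[C@@H](O)c3ccc(OCc4ccccc4)c(OC)c3)c2)ccc1OCc1ccccc1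
F0 | step 20 | none | none
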